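**Plan** (labdane numbering: ring A = C1–C5, C10; ring B = C5–C10; C11–C16 side chain; C17 on C8; C20 on C10)

- Retrosynthesis: remove the C16 acetate, cut C12–C13 (sp3–sp2 coupling), take C11=C12 back to a C11 aldehyde and the C17 ester back to a silyloxymethyl group with C8 inverted, then cut C5–C10 and C8–C9 together.
- Enabling feature: ring B is a cyclohexene whose C6=C7 bond lies opposite the C9–C10 edge; C9 carries C11, C8 carries C17, and ring A (C1–C4) spans C10 and C5. This is the pattern left by an intramolecular [4+2] of a 3-methyl-2,8,10-trienal.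
- The acyclic trienal is cut at C9=C10/C11 (alkyne methylalumination, formaldehyde), at C5=C6 (vinylogous HWE) and at C3–C4 (nitrile alkylation).
- Forward: the chain is assembled linearly (steps 1–8), rings A and B close together (step 9), C17 is oxidised and C8 inverted (steps 10–14), and the C13–C16 unit is joined last (steps 15–17).
- Stereochemistry: a chiral oxazaborolidinium catalyst sets the absolute sense; the E-enal, E,E-diene and endo-formyl approach set C5, C9 and C10 and give C8 as the epimer, which is corrected by equilibrating the ester to the equatorial position; the C13=C14 geometry comes from anti-hydroiodination and is kept in the coupling.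

Key step: step 9

Remark: the sense of induction of the (S)-oxazaborolidinium catalyst is assigned from the formyl C–H···O binding model (diene adds to the Re face of C9); this is an assumption, and the equally accessible (R)-catalyst would be used if the first run showed the opposite sense.
Remark: carbanions made by simple deprotonation (lithiated nitrile, phosphonate anion, ester dienolate) are treated as the reacting form of the numbered compound and carry no number of their own.

**Route**

Step 1
Reactants: 1 isobutyronitrile; 2 (5-chloropent-1-yn-1-yl)trimethylsilane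
Product: 3 2,2-dimethyl-7-(trimethylsilyl)hept-6-ynenitrile
Conditions: LDA, THF, −78 °C; then 2, DMPU, −78 °C → rt
Reagents that add atoms: none
Why: α-Alkylation of a nitrile anion: lithiated isobutyronitrile is small, strongly nucleophilic and cannot self-condense, so it should displace the primary chloride (SN2) and create the quaternary carbon that becomes C4, while the silyl cap keeps the alkyne from being deprotonated.

Step 2
Reactants: 3 2,2-dimethyl-7-(trimethylsilyl)hept-6-ynenitrile
Product: 5 2,2-dimethyl-7-(trimethylsilyl)hept-6-ynal, via aluminated aldimine 4 (not isolated)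
Conditions: DIBAL-H, CH2Cl2, −78 → −20 °C; then 1 M HCl, 0 °C
Reagents that add atoms: water, O
Why: DIBAL half-reduction of a tertiary nitrile stops at the N-aluminated aldimine, which is hydrolysed on brief acidic work-up to the neopentyl aldehyde, and the silylalkyne is not hydroaluminated at this temperature.

Step 3
Reactants: 5 2,2-dimethyl-7-(trimethylsilyl)hept-6-ynal; 6 triethyl 4-phosphonocrotonate
Product: 7 ethyl (2E,4E)-6,6-dimethyl-11-(trimethylsilyl)undeca-2,4-dien-10-ynoate
Conditions: 6, LiHMDS, THF, −78 °C; then 5, −78 → 0 °C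
Reagents that add atoms: none
Why: Vinylogous Horner–Wadsworth–Emmons olefination of a non-enolisable aldehyde with a stabilised phosphonate anion should give the new C5=C6 bond E (thermodynamic control next to the quaternary carbon) and keep the E geometry already present in the crotonate.

Step 4
Reactants: 7 ethyl (2E,4E)-6,6-dimethyl-11-(trimethylsilyl)undeca-2,4-dien-10-ynoate
Product: 8 (2E,4E)-6,6-dimethyl-11-(trimethylsilyl)undeca-2,4-dien-10-yn-1-ol
Conditions: DIBAL-H, CH2Cl2, −78 °C; Rochelle salt work-up
Reagents that add atoms: none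
Why: DIBAL 1,2-reduction of a conjugated dienoate gives the dienol without touching the diene or the silylalkyne, which removes the carbonyl group from the future diene.

Step 5
Reactants: 8 (2E,4E)-6,6-dimethyl-11-(trimethylsilyl)undeca-2,4-dien-10-yn-1-ol
Product: 9 tert-butyl{[(2E,4E)-6,6-dimethyl-11-(trimethylsilyl)undeca-2,4-dien-10-yn-1-yl]oxy}dimethylsilane
Conditions: TBSCl, imidazole, CH2Cl2, 0 °C → rt
Reagents that add atoms: tert-butyldimethylsilyl chloride, CC(C)(C)[Si](C)(C)Cl
Why: Imidazole-promoted O-silylation of an unhindered primary alcohol protects the future C17 oxygen as an ether that tolerates organoaluminium reagents, ylides and the Lewis-acid catalyst.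

Step 6
Reactants: 9 tert-butyl{[(2E,4E)-6,6-dimethyl-11-(trimethylsilyl)undeca-2,4-dien-10-yn-1-yl]oxy}dimethylsilane
Product: 10 tert-butyl{[(2E,4E)-6,6-dimethylundeca-2,4-dien-10-yn-1-yl]oxy}dimethylsilane
Conditions: K2CO3 (cat.), MeOH, rt
Reagents that add atoms: none
Why: Base-catalysed methanolysis cleaves the C(sp)–Si bond selectively (protodesilylation), because an alkynyl anion is a far better leaving group from silicon than the alkoxide of the O-TBS ether.

Step 7
Reactants: 10 tert-butyl{[(2E,4E)-6,6-dimethylundeca-2,4-dien-10-yn-1-yl]oxy}dimethylsilane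
Product: 12 (2E,8E,10E)-12-[(tert-butyldimethylsilyl)oxy]-3,7,7-trimethyldodeca-2,8,10-trien-1-ol, via alkenylalane 11 (not isolated)
Conditions: Me3Al, Cp2ZrCl2 (20 mol %), H2O (1 equiv), CH2Cl2, −23 °C; then (CH2O)n, −23 °C → rt
Reagents that add atoms: trimethylaluminium, C[Al](C)C; paraformaldehyde (as formaldehyde), C=O
Why: Negishi zirconium-catalysed methylalumination adds CH3 and Al syn across the terminal alkyne (methyl to the internal carbon) and the alkenylalane is hydroxymethylated with retention, so the trisubstituted C9=C10 alkene should form as the E isomer only, which a ketone olefination would not guarantee.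

Step 8
Reactants: 12 (2E,8E,10E)-12-[(tert-butyldimethylsilyl)oxy]-3,7,7-trimethyldodeca-2,8,10-trien-1-ol
Product: 13 (2E,8E,10E)-12-[(tert-butyldimethylsilyl)oxy]-3,7,7-trimethyldodeca-2,8,10-trienal
Conditions: MnO2, CH2Cl2, rt
Reagents that add atoms: none
Why: Allylic oxidation with activated MnO2 is selective for the allylic alcohol, is neutral, and should not isomerise the enal or disturb the silyl dienyl ether.

Step 9
Reactants: 13 (2E,8E,10E)-12-[(tert-butyldimethylsilyl)oxy]-3,7,7-trimethyldodeca-2,8,10-trienal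
Product: 14 (1R,2R,4aR,8aR)-2-({[tert-butyl(dimethyl)silyl]oxy}methyl)-5,5,8a-trimethyl-1,2,4a,5,6,7,8,8a-octahydronaphthalene-1-carbaldehyde (trans-decalin; C20, C11 and C17 all on one face; 8-epi)
Conditions: (S)-o-tolyl-CBS-oxazaborolidine (20 mol %), Tf2NH (18 mol %), CH2Cl2, −78 → −20 °C
Reagents that add atoms: none
Why: Proposed new method: the oxazaborolidinium cation binds the formyl oxygen of 13 (B–O coordination backed by a formyl C–H···O contact), lowers the enal LUMO and lets the tethered E,E-diene add in a concerted, asynchronous, suprafacial [4+2] step in which C5–C10 forms ahead of C8–C9; the closest known reaction type is the chiral oxazaborolidinium- or imidazolidinone-catalysed intramolecular Diels–Alder reaction of 2,8,10-trienals that lack the β-substituent, and a Lewis acid is preferred over an amine because an iminium ion of a β,β-disubstituted enal would scramble the C9=C10 geometry through its dienamine. Ring B (C5–C10) is closed as the new cyclohexene by the cycloaddition itself, with its alkene born at C6=C7, and ring A (C1–C5, C10) is closed as the six-membered tether ring in the fused (type 1) mode through a chair-like C1–C4 chain. C9 and C10 are related by the E geometry of the enal (formyl and C20 methyl stay cis), C5 by the endo-formyl approach with the tether anti to the formyl group (trans ring fusion), and C8 by the E geometry of the distal diene bond, which places C17 cis to C11 (the C8 epimer of the target, corrected in step 14). The absolute sense at all four centres comes from the catalyst, whose aryl group should cover the Si face of C9 so that C8 bonds to its Re face. The step needs enal-face and endo/exo selectivity and intact alkene geometries; the gem-dimethyl group at C4 favours the folded rotamer, the diene carries no electron-withdrawing group, and the bulky silyl ether should not compete for boron.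

Step 10
Reactants: 14 the cycloadduct aldehyde
Product: 15 tert-butyl{[(1R,2R,4aR,8aS)-1-ethenyl-5,5,8a-trimethyl-1,2,4a,5,6,7,8,8a-octahydronaphthalen-2-yl]methoxy}dimethylsilane
Conditions: Ph3PCH3Br, KHMDS, THF, 0 °C; then 14, 0 °C → rt
Reagents that add atoms: methyltriphenylphosphonium bromide, C[P+](c1ccccc1)(c1ccccc1)c1ccccc1.[Br-]
Why: Wittig methylenation with the small, reactive unstabilised ylide converts the hindered C11 aldehyde into the C11=C12 vinyl group, and C9 is not at risk because its equatorial substituent is already the preferred arrangement (the 8a descriptor changes only through CIP priorities).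

Step 11
Reactants: 15 the vinyl silyl ether
Product: 16 [(1R,2R,4aR,8aS)-1-ethenyl-5,5,8a-trimethyl-1,2,4a,5,6,7,8,8a-octahydronaphthalen-2-yl]methanol
Conditions: TBAF, THF, 0 °C → rt
Reagents that add atoms: none
Why: Fluoride-induced desilylation frees the C17 primary alcohol, and nothing else in the molecule (two alkenes, no carbonyl group) responds to fluoride.

Step 12
Reactants: 16 the C17 alcohol
Product: 18 (1R,2R,4aR,8aS)-1-ethenyl-5,5,8a-trimethyl-1,2,4a,5,6,7,8,8a-octahydronaphthalene-2-carboxylic acid, via 8-epi C17 aldehyde 17 (not isolated)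
Conditions: TEMPO (20 mol %), PhI(OAc)2 (2.2 equiv), MeCN/H2O (1:1), rt
Reagents that add atoms: water, O
Why: Oxoammonium (TEMPO/PhI(OAc)2) oxidation takes the primary alcohol through the aldehyde hydrate to the acid in one flask under weakly acidic conditions, which spare both alkenes and keep the β,γ-unsaturated aldehyde from being exposed to base.

Step 13
Reactants: 18 the 8-epi acid
Product: 19 methyl (1R,2R,4aR,8aS)-1-ethenyl-5,5,8a-trimethyl-1,2,4a,5,6,7,8,8a-octahydronaphthalene-2-carboxylate
Conditions: TMSCHN2, MeOH/toluene, 0 °C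
Reagents that add atoms: trimethylsilyldiazomethane, C[Si](C)(C)C=[N+]=[N-]
Why: O-Methylation of the carboxylic acid with TMS-diazomethane in methanol is neutral and fast, so the ester forms without touching C8 or the C6=C7 alkene.

Step 14
Reactants: 19 the 8-epi methyl ester
Product: 20 methyl (1R,2S,4aR,8aS)-1-ethenyl-5,5,8a-trimethyl-1,2,4a,5,6,7,8,8a-octahydronaphthalene-2-carboxylate
Conditions: NaOMe (0.5 equiv), MeOH, 0 °C → rt, monitored; AcOH quench
Reagents that add atoms: none
Why: Base-mediated α-epimerisation of an ester through its dienolate: the ester of 19 is pseudo-axial and syn to the axial C20 methyl, so reversible C8 deprotonation and α-reprotonation should move it to the pseudo-equatorial position of 20; α-protonation of a dienolate is kinetically faster than γ-protonation, so the reaction is quenched as soon as 19 is consumed and before the alkene drifts to C7=C8.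

Step 15
Reactants: 21 methyl 4-hydroxybut-2-ynoate
Product: 22 methyl (2Z)-4-hydroxy-3-iodobut-2-enoate
Conditions: NaI, AcOH, 115 °C
Reagents that add atoms: sodium iodide, [Na+].[I-]
Why: Hydroiodination of an ynoate by conjugate addition of iodide and anti protonation of the allenoate should give the (Z)-β-iodoenoate, in which the hydroxymethyl group is trans to the ester and cannot lactonise.

Step 16
Reactants: 20 the equatorial vinyl ester; 22 methyl (2Z)-4-hydroxy-3-iodobut-2-enoate
Product: 24 methyl (1R,2S,4aR,8aS)-1-[(3E)-3-(hydroxymethyl)-5-methoxy-5-oxopent-3-en-1-yl]-5,5,8a-trimethyl-1,2,4a,5,6,7,8,8a-octahydronaphthalene-2-carboxylate, via B-alkyl-9-BBN borane 23 (not isolated)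
Conditions: 9-BBN-H, THF, 0 °C → rt; then 22, PdCl2(dppf) (5 mol %), AsPh3, 3 M aq. K3PO4, DMF, rt
Reagents that add atoms: none
Why: 9-BBN hydroborates only the monosubstituted C11=C12 alkene (boron to C12) and the primary alkylborane then couples with the β-iodoenoate in a B-alkyl Suzuki–Miyaura reaction with retention of alkene geometry, so C12 ends cis to the ester (the descriptor changes from Z to E only because carbon replaces iodine).

Step 17
Reactants: 24 the C16 alcohol
Product: 25 methyl (1R,2S,4aR,8aS)-1-[(3E)-3-(acetoxymethyl)-5-methoxy-5-oxopent-3-en-1-yl]-5,5,8a-trimethyl-1,2,4a,5,6,7,8,8a-octahydronaphthalene-2-carboxylate (CNP0190145.1)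
Conditions: Ac2O, pyridine, DMAP (cat.), CH2Cl2, 0 °C → rt
Reagents that add atoms: acetic anhydride, CC(=O)OC(C)=O
Why: DMAP-catalysed acetylation of the primary allylic alcohol is fast under weakly basic conditions that should neither epimerise C8 nor isomerise either alkene.

**Compound list**

1 | isobutyronitrile | CC(C)C#N | starting material
2 | (5-chloropent-1-yn-1-yl)trimethylsilane | C[Si](C)(C)C#CCCCCl | starting material
3 | 2,2-dimethyl-7-(trimethylsilyl)hept-6-ynenitrile | C[Si](C)(C)C#CCCCC(C)(C)C#N | intermediate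
4 | N-(diisobutylalumino)-2,2-dimethyl-7-(trimethylsilyl)hept-6-yn-1-imine | CC(C)C[Al](CC(C)C)N=CC(C)(C)CCCC#C[Si](C)(C)C | intermediate
5 | 2,2-dimethyl-7-(trimethylsilyl)hept-6-ynal | C[Si](C)(C)C#CCCCC(C)(C)C=O | intermediate
6 | triethyl 4-phosphonocrotonate | CCOC(=O)/C=C/CP(=O)(OCC)OCC | starting material
7 | ethyl (2E,4E)-6,6-dimethyl-11-(trimethylsilyl)undeca-2,4-dien-10-ynoate | CCOC(=O)/C=C/C=C/C(C)(C)CCCC#C[Si](C)(C)C | intermediate
8 | (2E,4E)-6,6-dimethyl-11-(trimethylsilyl)undeca-2,4-dien-10-yn-1-ol | OC/C=C/C=C/C(C)(C)CCCC#C[Si](C)(C)C | intermediate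
9 | tert-butyl{[(2E,4E)-6,6-dimethyl-11-(trimethylsilyl)undeca-2,4-dien-10-yn-1-yl]oxy}dimethylsilane | CC(C)(C)[Si](C)(C)OC/C=C/C=C/C(C)(C)CCCC#C[Si](C)(C)C | intermediate
10 | tert-butyl{[(2E,4E)-6,6-dimethylundeca-2,4-dien-10-yn-1-yl]oxy}dimethylsilane | CC(C)(C)[Si](C)(C)OC/C=C/C=C/C(C)(C)CCCC#C | intermediate
11 | [(1E,7E,9E)-11-{[tert-butyl(dimethyl)silyl]oxy}-2,6,6-trimethylundeca-1,7,9-trien-1-yl]dimethylalumane | C[Al](C)/C=C(\C)CCCC(C)(C)/C=C/C=C/CO[Si](C)(C)C(C)(C)C | intermediate
12 | (2E,8E,10E)-12-[(tert-butyldimethylsilyl)oxy]-3,7,7-trimethyldodeca-2,8,10-trien-1-ol | OC/C=C(\C)CCCC(C)(C)/C=C/C=C/CO[Si](C)(C)C(C)(C)C | intermediate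
13 | (2E,8E,10E)-12-[(tert-butyldimethylsilyl)oxy]-3,7,7-trimethyldodeca-2,8,10-trienal | O=C/C=C(\C)CCCC(C)(C)/C=C/C=C/CO[Si](C)(C)C(C)(C)C | intermediate
14 | (1R,2R,4aR,8aR)-2-({[tert-butyl(dimethyl)silyl]oxy}methyl)-5,5,8a-trimethyl-1,2,4a,5,6,7,8,8a-octahydronaphthalene-1-carbaldehyde | O=C[C@@H]1[C@H](CO[Si](C)(C)C(C)(C)C)C=C[C@@H]2C(C)(C)CCC[C@@]12C | intermediate
15 | tert-butyl{[(1R,2R,4aR,8aS)-1-ethenyl-5,5,8a-trimethyl-1,2,4a,5,6,7,8,8a-octahydronaphthalen-2-yl]methoxy}dimethylsilane | C=C[C@@H]1[C@H](CO[Si](C)(C)C(C)(C)C)C=C[C@@H]2C(C)(C)CCC[C@@]12C | intermediate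
16 | [(1R,2R,4aR,8aS)-1-ethenyl-5,5,8a-trimethyl-1,2,4a,5,6,7,8,8a-octahydronaphthalen-2-yl]methanol | C=C[C@@H]1[C@H](CO)C=C[C@@H]2C(C)(C)CCC[C@@]12C | intermediate
17 | (1R,2R,4aR,8aS)-1-ethenyl-5,5,8a-trimethyl-1,2,4a,5,6,7,8,8a-octahydronaphthalene-2-carbaldehyde | C=C[C@@H]1[C@H](C=O)C=C[C@@H]2C(C)(C)CCC[C@@]12C | intermediate
18 | (1R,2R,4aR,8aS)-1-ethenyl-5,5,8a-trimethyl-1,2,4a,5,6,7,8,8a-octahydronaphthalene-2-carboxylic acid | C=C[C@@H]1[C@H](C(=O)O)C=C[C@@H]2C(C)(C)CCC[C@@]12C | intermediate
19 | methyl (1R,2R,4aR,8aS)-1-ethenyl-5,5,8a-trimethyl-1,2,4a,5,6,7,8,8a-octahydronaphthalene-2-carboxylate | C=C[C@@H]1[C@H](C(=O)OC)C=C[C@@H]2C(C)(C)CCC[C@@]12C | intermediate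
20 | methyl (1R,2S,4aR,8aS)-1-ethenyl-5,5,8a-trimethyl-1,2,4a,5,6,7,8,8a-octahydronaphthalene-2-carboxylate | C=C[C@@H]1[C@@H](C(=O)OC)C=C[C@@H]2C(C)(C)CCC[C@@]12C | intermediate
21 | methyl 4-hydroxybut-2-ynoate | COC(=O)C#CCO | starting material
22 | methyl (2Z)-4-hydroxy-3-iodobut-2-enoate | COC(=O)/C=C(\I)CO | intermediate
23 | methyl (1R,2S,4aR,8aS)-1-[2-(9-borabicyclo[3.3.1]nonan-9-yl)ethyl]-5,5,8a-trimethyl-1,2,4a,5,6,7,8,8a-octahydronaphthalene-2-carboxylate | C1CCC2CCCC1B2CC[C@@H]3[C@@H](C(=O)OC)C=C[C@@H]4C(C)(C)CCC[C@@]34C | intermediate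
24 | methyl (1R,2S,4aR,8aS)-1-[(3E)-3-(hydroxymethyl)-5-methoxy-5-oxopent-3-en-1-yl]-5,5,8a-trimethyl-1,2,4a,5,6,7,8,8a-octahydronaphthalene-2-carboxylate | COC(=O)/C=C(\CC[C@@H]1[C@@H](C(=O)OC)C=C[C@@H]2C(C)(C)CCC[C@@]12C)CO | intermediate
25 | methyl (1R,2S,4aR,8aS)-1-[(3E)-3-(acetoxymethyl)-5-methoxy-5-oxopent-3-en-1-yl]-5,5,8a-trimethyl-1,2,4a,5,6,7,8,8a-octahydronaphthalene-2-carboxylate | COC(=O)/C=C(\CC[C@@H]1[C@@H](C(=O)OC)C=C[C@@H]2C(C)(C)CCC[C@@]12C)COC(C)=O | target

**Step count and risks**

Total steps: 17. Longest linear sequence: 16 (steps 1–14, 16, 17); step 15 is a one-step side branch.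

Steps most likely to fail:

1. Step 9 (proposed new method). The β,β-disubstituted enal may bind or react too slowly, so that an uncatalysed or achiral-acid pathway takes over. Other failure modes are poor discrimination of the enal faces, leakage through the exo (cis-fused) transition state and acid-induced ionisation of the dienylic silyl ether. The fallback uses known chemistry, sets out from 13 and returns at 16. Compound 13 is cyclised without chiral control, thermally (toluene, BHT, 150 °C, sealed tube) or with Me2AlCl (CH2Cl2, −78 → −20 °C), to the racemic trans-fused cycloadduct F1. Methylenation and desilylation as in steps 10 and 11 give the racemic vinyl silyl ether F2 and the racemic alcohol F3. The alcohol is esterified with (S)-O-methylmandelic acid (DCC, DMAP, CH2Cl2) and the two diastereomeric esters are separated by chromatography or crystallisation. The (S)-O-methylmandelate of the (1R,2R,4aR,8aS)-alcohol F4 is then methanolysed (K2CO3, MeOH) to 16.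

2. Step 14. Migration of the C6=C7 alkene into conjugation with the ester may keep pace with inversion at C8, or the inversion may stall before completion. The fallback sets out from 16 and returns at 20; it moves the inversion to the aldehyde oxidation level, where the α-hydrogen is far more acidic and a weak amine base at low temperature suffices. Compound 16 is oxidised with Dess–Martin periodinane (NaHCO3, CH2Cl2) to the aldehyde 17, which is isolated this time. DBU (cat.) in CH2Cl2 at −40 °C should epimerise it to the C8-epimeric aldehyde F5. Pinnick oxidation (NaClO2, NaH2PO4, 2-methyl-2-butene, t-BuOH/H2O) gives the equatorial acid F6, and TMSCHN2 gives 20.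

3. Step 16. The aqueous base of the coupling may epimerise C8 or move the ring alkene, or protodeboronation of the alkylborane may outrun transmetallation. The fallback sets out from 20 and returns at 25 by a base-free Negishi coupling. Hydroboration of 20 with 9-BBN (borane 23) followed by oxidation with NaBO3·4H2O gives the primary alcohol F7. Appel iodination (I2, PPh3, imidazole) gives the iodide F8, and zinc insertion (Zn, LiCl, THF) gives the alkylzinc iodide F9. This is coupled (Pd(PPh3)4, THF/DMA, rt) with methyl (2Z)-4-acetoxy-3-iodobut-2-enoate F10, made from 22 with Ac2O/pyridine, to give 25 directly.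

Further compounds
F1 | step 9 | racemic (1R*,2R*,4aR*,8aR*)-2-({[tert-butyl(dimethyl)silyl]oxy}methyl)-5,5,8a-trimethyl-1,2,4a,5,6,7,8,8a-octahydronaphthalene-1-carbaldehyde | O=C[C@@H]1[C@H](CO[Si](C)(C)C(C)(C)C)C=C[C@@H]2C(C)(C)CCC[C@@]12C.O=C[C@H]1[C@@H](CO[Si](C)(C)C(C)(C)C)C=C[C@H]2C(C)(C)CCC[C@]12C
F2 | step 9 | racemic tert-butyl{[(1R*,2R*,4aR*,8aS*)-1-ethenyl-5,5,8a-trimethyl-1,2,4a,5,6,7,8,8a-octahydronaphthalen-2-yl]methoxy}dimethylsilane | C=C[C@@H]1[C@H](CO[Si](C)(C)C(C)(C)C)C=C[C@@H]2C(C)(C)CCC[C@@]12C.C=C[C@H]1[C@@H](CO[Si](C)(C)C(C)(C)C)C=C[C@H]2C(C)(C)CCC[C@]12C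
F3 | step 9 | racemic [(1R*,2R*,4aR*,8aS*)-1-ethenyl-5,5,8a-trimethyl-1,2,4a,5,6,7,8,8a-octahydronaphthalen-2-yl]methanol | C=C[C@@H]1[C@H](CO)C=C[C@@H]2C(C)(C)CCC[C@@]12C.C=C[C@H]1[C@@H](CO)C=C[C@H]2C(C)(C)CCC[C@]12C
F4 | step 9 | [(1R,2R,4aR,8aS)-1-ethenyl-5,5,8a-trimethyl-1,2,4a,5,6,7,8,8a-octahydronaphthalen-2-yl]methyl (2S)-2-methoxy-2-phenylacetate | C=C[C@@H]1[C@H](COC(=O)[C@@H](OC)c2ccccc2)C=C[C@@H]3C(C)(C)CCC[C@@]13C
F5 | step 14 | (1R,2S,4aR,8aS)-1-ethenyl-5,5,8a-trimethyl-1,2,4a,5,6,7,8,8a-octahydronaphthalene-2-carbaldehyde | C=C[C@@H]1[C@@H](C=O)C=C[C@@H]2C(C)(C)CCC[C@@]12C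
F6 | step 14 | (1R,2S,4aR,8aS)-1-ethenyl-5,5,8a-trimethyl-1,2,4a,5,6,7,8,8a-octahydronaphthalene-2-carboxylic acid | C=C[C@@H]1[C@@H](C(=O)O)C=C[C@@H]2C(C)(C)CCC[C@@]12C
F7 | step 16 | methyl (1R,2S,4aR,8aS)-1-(2-hydroxyethyl)-5,5,8a-trimethyl-1,2,4a,5,6,7,8,8a-octahydronaphthalene-2-carboxylate | OCC[C@@H]1[C@@H](C(=O)OC)C=C[C@@H]2C(C)(C)CCC[C@@]12C
F8 | step 16 | methyl (1R,2S,4aR,8aS)-1-(2-iodoethyl)-5,5,8a-trimethyl-1,2,4a,5,6,7,8,8a-octahydronaphthalene-2-carboxylate | ICC[C@@H]1[C@@H](C(=O)OC)C=C[C@@H]2C(C)(C)CCC[C@@]12C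
F9 | step 16 | {2-[(1R,2S,4aR,8aS)-2-(methoxycarbonyl)-5,5,8a-trimethyl-1,2,4a,5,6,7,8,8a-octahydronaphthalen-1-yl]ethyl}zinc iodide | I[Zn]CC[C@@H]1[C@@H](C(=O)OC)C=C[C@@H]2C(C)(C)CCC[C@@]12C
F10 | step 16 | methyl (2Z)-4-acetoxy-3-iodobut-2-enoate | COC(=O)/C=C(\I)COC(C)=O
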